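Start from a one-step world: each bit of solid substrate lost turns up as target. The epsilon run denies that world, so ask what it gives instead.

| flask | solid substrate | gas phase | remark | time |
|---|---|---|---|---|
| epsilon | 0.055 M | 23 mM (held) | run made earlier |  |
| alder | 0.080 M | 23 mM (held) |  | 3.0 min |
| cedar | 0.025 M | 23 mM (held) |  | 3.0 min |
| elm | 0.050 M | 23 mM (held) |  | 3.0 min |
| ash | 0.012 M | 23 mM (held) |  | 3.0 min |
| birch | 0.20 M | 23 mM (held) |  | 3.0 min |

epsilon run (percent of the solid substrate charged)

| time / s | target / % | solid substrate / % |
|---|---|---|
| 10.0 | 0.1 | 75.8 |
| 12.0 | 0 | 75.9 |
| 25.0 | 3.4 | 60.5 |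
| 60.0 | 12.1 | 28.0 |

(readings scatter by 1 percentage point)

- at the start none of the gas phase is in solution
- at the start none of the solid substrate is in solution
- what has only dissolved of solid substrate counts as not reacted
- a reading or a percentage of target counts all its forms, free or not

- ranking by amount of target, in percent of the solid substrate charged, from high to low, at 3.0 min (alder / cedar / elm / ash / birch)
- the same order at 40 s (alder / cedar / elm / ash / birch)
- the amount of target, in percent of the solid substrate charged of the flask you put first, at 3.0 min
- the amount of target, in percent of the solid substrate charged of the flask you put last, at 3.0 min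

How much target comes per solid substrate lost? Take the epsilon readings at 25.0 s and 60.0 s. The solid falls by 32 percentage points while target rises by 8.7 points. Divide gain by loss and time drops out: 0.268. Call this the yield share, target gained per solid substrate lost, a selectivity read from the run. Treat it as a reading, since each number behind it has a scatter of 1 point.

How far does the solid get? Over the same stretch it falls at 0.511 mM s⁻¹. In 3.0 min that takes 92.0 mM, a little more than alder's charge of 0.080 M. So expect alder's solid to last nearly to the end.

Which flask leads? Elm, cedar and ash hold less solid than alder, so expect their solid to go sooner. The epsilon run gives no share for that later stretch, since it still holds 28.0 % of solid at its last reading. Birch holds more than that rate removes, so it keeps solid at the end. Put alder first, as the flask whose charge that rate about uses up in 3.0 min, at about 26.8 % by my reckoning.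

The forecast gave alder > elm > cedar > birch > ash at 3.0 min, cedar > elm > alder > birch > ash at 40 s, top 20.5 % and low 0.2 %, on the ground that “roughly a quarter of the substrate consumed after the sink becomes target”; its top stands below mine.

The flasks give alder > elm > cedar > birch > ash at 3.0 min and ash > cedar > elm > alder > birch at 40 s, with top 28.0 % and low 8.53 %.

    gas phase ⇌ dissolved gas, rate k1*(csat - [dissolved gas]) (kL = 0.00790 s⁻¹)
    starting material + dissolved gas ⇌ target (K = 120 M⁻¹, k = 11.0 M⁻¹ s⁻¹)
    starting material → side product (k = 0.0240 s⁻¹)
    crystals ⇌ target, rate k4*(cs4 - [target]) while solid is left; crystals form when [target] > cs4 (solubility = 2.30 mM, k = 0.110 s⁻¹)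
    solid substrate ⇌ starting material, rate k5*(cs5 - [starting material]) while solid is left; crystals form when [starting material] > cs5 (solubility = 19.0 mM, k = 0.100 s⁻¹)

In alder at 1.50 min, gas phase passes into solution at 0.157 mM s⁻¹ and solid substrate dissolves at 0.492 mM s⁻¹, a ratio of 0.319. At 1.03 min, alder makes dissolved gas 1.06 times as fast as it uses it, each step taken net. Alder has lost 100 % of its solid substrate at 3.00 min, so the yield share gives 26.8 %, against 28.0 % of target, crystals counted. A neighbour of alder with 0.32 M of solid substrate has lost 30.6 % of it at 3.00 min, so the share gives 8.20 %, and that flask holds 7.96 %.

The readings are calculated on assumed constants; noise was put on by code.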